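# Plakortone N by stereoretentive palladium cycloetherification of a hydroxy vinyl oxirane

## Analysis of the target

Plakortone N is a cis-fused tetrahydrofuro[3,2-b]furan-2(3H)-one: a γ-lactone (O1, C2, C3, C3a, C6a) shares the C3a–C6a bond with an oxolane (O4, C5, C6, C6a, C3a). C5 carries a methyl group and an unbranched 12-(4-hydroxyphenyl)dodecyl chain (C1'–C12'); C6a carries a methyl group. The three stereocentres are (3aS,5S,6aS). C5 and C6a are fully substituted carbinol carbons in a 1,3-relationship across the C6 methylene, and C3a is a secondary ether carbon tied to C6a by the cis ring fusion. C5 is the awkward centre: its two exocyclic carbon substituents, methyl and a long n-alkyl chain, differ too little for a reagent to tell apart or to steer anything else, and it bears no hydrogen through which it could be corrected later. Sensitive features are the lactone, the β-alkoxy carbonyl relationship O4–C3a–C3–C2 (base can open the oxolane by elimination) and the electron-rich phenol, which must be masked during organometallic and oxidative steps. The strategy rests on the O4–C3a bond. It joins the tertiary oxygen of C5 to a carbon whose neighbour C6a bears oxygen and which carries the two-carbon arm C3–C2. Read backwards, that is the pattern left when a hydroxyl group opens a vinyl oxirane (C6a–O–C3a, with C3 and the future C2 as the vinyl group) at its allylic carbon.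

## Retrosynthetic reasoning

**23 ⇒ 22.** The phenol is unmasked last by cutting the benzylic C–O bond of benzyl ether 22. A benzyl ether tolerates every reagent class used earlier. Its hydrogenolysis is only safe once no alkene remains, which is the case at the end.

**22 ⇒ 19 ⇒ 17.** The lactone is cut at the acyl bond O1–C2 and C2 is lowered to the alcohol level, giving the 1,4-diol 19. Its primary hydroxyl is traced to the terminal carbon of a vinyl group on C3a in 17. Nothing stereochemical happens here. The forward steps are an anti-Markovnikov hydration and an oxidation that stops at the lactone because the cis tertiary hydroxyl on C6a captures the aldehyde.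

**17 ⇒ 16 (key disconnection).** The oxolane is cut at O4–C3a. The other ring C–O bonds (O4–C5, O1–C6a) sit at fully substituted carbons, where displacement is impossible and ionisation would lose configuration. O4–C3a sits at a secondary allylic carbon and can be formed stereospecifically from the vinyl oxirane 16. This lets both tertiary C–O bonds be carried in intact from simpler operations. The forward reaction must ionise only at C3a, return O4 to the face the oxirane oxygen left, and close the five-membered ring.

**16 ⇒ 15 ⇒ 14 ⇒ 13.** The vinyl group is cut at its C=C bond to the epoxy aldehyde 15, which comes from the epoxy alcohol 14. The oxirane is removed to give the (E)-allylic alcohol 13. The hydroxymethyl group is kept at this stage because it lets a Sharpless epoxidation set C6a and C3a together under reagent control, independently of C5. The (E) geometry is a requirement: with C6 trans to the hydroxymethyl carbon, the C6a methyl and the vinyl group end up cis on the oxirane, which the retention pathway needs.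

**13 ⇒ 10.** The C6a–CH3 bond and the C3a–C3 bond are cut across the terminal alkyne of 10. A syn methyl-metalation places methyl on C6a and the metal on C3a, and a one-carbon electrophile then supplies C3. The (E) geometry follows from the mechanism in one operation, and no separately prepared alkenyl halide is needed.

**10 ⇒ 9.** The C6–C6a bond is cut: a two-carbon alkynyl nucleophile opens oxirane 9 at its CH2, which becomes C6. The quaternary C5 is not touched.

**9 ⇒ 7 ⇒ 5 + 6.** The oxirane of 9 is re-formed from the 1,2-diol 7 through its primary carbon. Diol 7 is cut at C1'–C2', giving the chain Grignard reagent 6 and the oxirane CH2 of (R)-2-methylglycidol 5. C5 is thus bought from the chiral pool. The two CH2 arms of 5 are told apart by the order of use: the oxirane CH2 becomes C1' and the hydroxymethyl carbon becomes C6. With the (R) enantiomer this order gives (5S).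

**6 ⇒ 4 ⇒ 1 + 2.** The chain is cut at the benzylic C12'–C11' bond: the benzylic Grignard reagent 3 from chloride 1 is coupled once with the symmetrical dibromide 2 to give bromide 4.

## Alternatives that were turned down

**Alternative 1: cyclopentene template opened by ring-rearrangement and cross metathesis.**
- **Disconnection:** C3a=C3 (as a butenolide) and C1'=C2' are traced to one metathesis event. C5, C6 and C6a come from a cyclopentene, and O4–C3a is left to a later oxa-Michael closure.
- **Forward key step:** the acrylate A2, made from the meso diol A1, and the chain alkene A3 react with second-generation Grubbs catalyst RuCl2(=CHPh)(H2IMes)(PCy3). The ring opens, the butenolide closes and the chain is attached, giving A4.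
- **For:** the chain arrives late. One final hydrogenation would saturate C1'=C2' and remove the benzyl group. The ring fusion would come from a conjugate addition that can only give the cis-fused bicycle. On that point it is stronger than the chosen route, because it does not depend on the stereochemical fidelity of an allyl complex.
- **Against:** A1 is a meso bis-tertiary diol, and telling its two tertiary hydroxyls apart enantioselectively has no dependable solution. The whole absolute configuration would hang on that step. The cyclopentene is flanked by two quaternary carbons, so ring-opening is hindered and poorly driven by strain. The ruthenium alkylidene formed next to a quaternary centre must then undergo a slow cross metathesis in competition with dimerisation of A3.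
- **Comparison:** the chosen route takes C5 from compound 5 and C6a/C3a from a Sharpless epoxidation, two events whose sense and reliability are not in doubt.

**Alternative 2: titanium hetero-Pauson–Khand reaction.**
- **Disconnection:** C6a–C3a, C3–C2 and C2–O1 are cut at once, back to the keto vinyl ether A5.
- **Forward key step:** (EBTHI)Ti(CO)2, ethylenebis(tetrahydroindenyl)titanium dicarbonyl (divalent titanium), couples the ketone, the vinyl ether and CO to give A6, which is the same compound as 22.
- **For:** three bonds, both rings and two stereocentres in one step. In step economy it is clearly stronger than the chosen route.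
- **Against:** the reaction type is established for aryl ketones and enones tethered to simple alkenes, and dialkyl ketones turn over poorly. The oxatitanacycle would carry O4 β to the Ti–C3 bond, so β-alkoxide elimination, strongly favoured for an oxophilic early metal, would cut the tether. A5 is a β-alkoxy ketone open to elimination. The catalyst alone would have to choose the ketone face against a C5 centre that offers no bias, with matched and mismatched cases unknown.
- **Comparison:** the chosen route is longer, but every stereocentre is set by a mechanism that can be predicted.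

**Alternative 3: Ireland–Claisen relay with iodolactonisation.**
- **Disconnection:** C3–C3a by [3,3] rearrangement and O1–C6a by halolactonisation, back to the dihydrofuranyl acetate A7.
- **Forward key step:** LiN(iPr)2 and Me3SiCl convert A7 into its silyl ketene acetal, which rearranges. Iodine then closes the lactone to give the iodolactone A8, and a radical deiodination would lead to 22.
- **For:** suprafacial 1,3-chirality transfer is dependable. The iodolactonisation fixes C6a through the ring. That is at least as secure as reagent control, and the two-carbon arm comes from a simple acetate.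
- **Against:** in A7 the acetate is allylic to a cyclic enol ether, so ionisation to an oxygen-stabilised allyl cation threatens both its preparation and the enolisation. A7 needs C6 set relative to the adjacent C5, again against the methyl/chain pair, and that stereocentre is created only to be destroyed. Removing the iodine costs an extra step.
- **Comparison:** the chosen route has no throw-away stereocentre and no halogen to remove, and its sensitive intermediate, the vinyl oxirane 16, is used in the step right after it is made.

Key step: step 9

Remark: the locants O1, C2, C3, C3a, O4, C5, C6, C6a and C1'–C12' of target 23 are used for the corresponding atoms of all intermediates; (R)-2-methylglycidol 5 is assumed to be available in high enantiomeric purity.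

## Route

Step 1
Reactants: 1 4-(benzyloxy)benzyl chloride; 2 1,10-dibromodecane
Product: 4 1-(benzyloxy)-4-(11-bromoundecyl)benzene, via benzylic Grignard reagent 3 (not isolated)
Conditions: Mg, THF, 0 °C (slow addition of 1); then added to 2 (3 equiv), Li2CuCl4 (3 mol%), THF, −10 °C to rt
Reagents that add atoms: none
Why: Copper-catalysed Grignard cross-coupling with a primary alkyl bromide; slow formation of 3 at 0 °C limits Wurtz dimerisation, and the excess of the symmetrical dibromide 2 (recoverable) suppresses double coupling.

Step 2
Reactants: 4 1-(benzyloxy)-4-(11-bromoundecyl)benzene; 5 (R)-2-methylglycidol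
Product: 7 (2S)-14-[4-(benzyloxy)phenyl]-2-methyltetradecane-1,2-diol, via chain Grignard reagent 6 (not isolated)
Conditions: Mg, THF, 40 °C; then 5 (0.43 equiv relative to 6), CuI (10 mol%), THF, −40 to 0 °C; aq. NH4Cl
Reagents that add atoms: none
Why: Copper-catalysed Grignard opening of an oxirane: one equivalent of 6 deprotonates the hydroxyl and a second attacks the unsubstituted oxirane CH2, so no bond to the quaternary stereocentre is made or broken; a Payne rearrangement of the alkoxide of this 2-substituted glycidol is degenerate and cannot erode the configuration.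

Step 3
Reactants: 7 (2S)-14-[4-(benzyloxy)phenyl]-2-methyltetradecane-1,2-diol
Product: 9 (2S)-2-{12-[4-(benzyloxy)phenyl]dodecyl}-2-methyloxirane, via primary tosylate 8 (not isolated)
Conditions: NaH (2.2 equiv), THF, 0 °C; N-tosylimidazole (1.05 equiv), 0 °C to rt
Reagents that add atoms: none
Why: One-pot diol-to-oxirane conversion: the unhindered primary alkoxide is sulfonylated selectively and the tertiary alkoxide displaces tosylate in a 3-exo-tet closure at the primary carbon, leaving the stereocentre untouched.

Step 4
Reactants: 9 (2S)-2-{12-[4-(benzyloxy)phenyl]dodecyl}-2-methyloxirane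
Product: 10 (4S)-16-[4-(benzyloxy)phenyl]-4-methylhexadec-1-yn-4-ol
Conditions: LiC≡CH·H2NCH2CH2NH2 (3 equiv), DMSO–THF, rt; aq. NH4Cl
Reagents that add atoms: lithium acetylide–ethylenediamine complex, [Li]C#C.NCCN
Why: SN2 opening of the 2,2-disubstituted oxirane at its CH2 by lithium acetylide in a dipolar solvent; no Lewis acid is present, so the Meinwald rearrangement that threatens such oxiranes is avoided.

Step 5
Reactants: 10 (4S)-16-[4-(benzyloxy)phenyl]-4-methylhexadec-1-yn-4-ol
Product: 13 (2E,5S)-17-[4-(benzyloxy)phenyl]-3,5-dimethylheptadec-2-ene-1,5-diol, via alkenylalane 11 (not isolated), via lithium alanate 12 (not isolated)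
Conditions: Me3Al (3.5 equiv), Cp2ZrCl2 (0.3 equiv), CH2Cl2, 0 °C to rt; volatiles removed; n-BuLi, THF–hexane, −78 to 0 °C; (CH2O)n, 0 °C to rt; aq. potassium sodium tartrate
Reagents that add atoms: trimethylaluminium, C[Al](C)C; paraformaldehyde (as formaldehyde), C=O
Why: Negishi zirconium-catalysed methylalumination adds methyl and aluminium syn across the terminal alkyne with methyl on the internal carbon, and the derived alanate is hydroxymethylated with retention, so the (E)-allylic alcohol follows from the mechanism; the tertiary hydroxyl is masked in the flask as its aluminium alkoxide.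

Step 6
Reactants: 13 (2E,5S)-17-[4-(benzyloxy)phenyl]-3,5-dimethylheptadec-2-ene-1,5-diol
Product: 14 [(2S,3S)-3-{(2S)-14-[4-(benzyloxy)phenyl]-2-hydroxy-2-methyltetradecyl}-3-methyloxiran-2-yl]methanol
Conditions: Ti(OiPr)4 (0.2 equiv), L-(+)-diisopropyl tartrate (0.25 equiv), t-BuOOH (2 equiv), 4 Å molecular sieves, CH2Cl2, −25 °C; aq. NaOH/NaCl work-up
Reagents that add atoms: tert-butyl hydroperoxide, CC(C)(C)OO
Why: Sharpless asymmetric epoxidation: the L-(+)-tartrate catalyst delivers oxygen to the face that gives the (2S,3S)-epoxy alcohol from an (E)-3,3-disubstituted allylic alcohol (the sense known for geraniol), so C6a and C3a are set together by the reagent and not by remote C5; the tertiary hydroxyl binds titanium poorly and the basic work-up spares the oxirane.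

Step 7
Reactants: 14 [(2S,3S)-3-{(2S)-14-[4-(benzyloxy)phenyl]-2-hydroxy-2-methyltetradecyl}-3-methyloxiran-2-yl]methanol
Product: 15 (2R,3S)-3-{(2S)-14-[4-(benzyloxy)phenyl]-2-hydroxy-2-methyltetradecyl}-3-methyloxirane-2-carbaldehyde
Conditions: SO3·pyridine, DMSO, iPr2NEt, CH2Cl2, 0 °C
Reagents that add atoms: none
Why: Parikh–Doering oxidation of the primary alcohol under mildly basic conditions; the tertiary hydroxyl cannot be oxidised and cannot form a lactol because C6 and the formyl group are trans on the oxirane, and the oxirane carbon next to the carbonyl does not epimerise (the descriptor changes to 2R only because the formyl group outranks C6a).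

Step 8
Reactants: 15 (2R,3S)-3-{(2S)-14-[4-(benzyloxy)phenyl]-2-hydroxy-2-methyltetradecyl}-3-methyloxirane-2-carbaldehyde
Product: 16 (2S)-14-[4-(benzyloxy)phenyl]-1-[(2S,3S)-3-ethenyl-2-methyloxiran-2-yl]-2-methyltetradecan-2-ol
Conditions: Ph3PCH3Br (3 equiv), KN(SiMe3)2 (2.8 equiv), THF, 0 °C; then 15, −78 to 0 °C; chromatography on Et3N-deactivated silica
Reagents that add atoms: methyltriphenylphosphonium bromide (as its ylide), C[P+](c1ccccc1)(c1ccccc1)c1ccccc1.[Br-]
Why: Wittig methylenation of an epoxy aldehyde with a non-stabilised ylide; the excess ylide covers the free tertiary hydroxyl, the oxirane configuration is untouched, and base-washed silica prevents acid-triggered opening of the vinyl oxirane by the C5 hydroxyl.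

Step 9
Reactants: 16 (2S)-14-[4-(benzyloxy)phenyl]-1-[(2S,3S)-3-ethenyl-2-methyloxiran-2-yl]-2-methyltetradecan-2-ol
Product: 17 (2S,3S,5S)-5-{12-[4-(benzyloxy)phenyl]dodecyl}-2-ethenyl-3,5-dimethyloxolan-3-ol
Conditions: Pd(PPh3)4 (5 mol%), degassed THF, 0 °C to rt
Reagents that add atoms: none
Why: Pd(PPh3)4 (zerovalent palladium) adds to the vinyl oxirane of 16 anti to the allylic C3a–O bond and gives a zwitterionic pi-allylpalladium alkoxide in which the former oxirane oxygen stays on C6a. Proton transfer from the neighbouring C5 hydroxyl (a 1,3-diol relationship with the C6a alkoxide) gives the C5 alkoxide, which attacks the proximal allyl carbon C3a on the face opposite the metal and releases the catalyst. The closest known reaction type is the Tsuji–Trost allylic etherification in its intramolecular hydroxy vinyl epoxide form, which gives 2-vinyl-3-hydroxy cyclic ethers. The oxolane (O4, C5, C6, C6a, C3a) closes by a 5-exo attack on the allyl terminus, formally a 5-endo opening of the oxirane that the pi-allyl pathway makes possible. C3a is the only stereocentre touched: ionisation inverts it and the anti attack of O4 inverts it again, so it keeps the configuration set in step 6, while C5 and C6a keep all their bonds. The step needs proximal rather than distal attack, which ring size secures (five-membered against seven-membered), and closure by O4 rather than by the C6a alkoxide, whose only ring-forming path to the distal carbon requires the disfavoured anti allyl geometry while its attack at C3a merely returns 16. It also needs ring closure to outrun pi-sigma-pi facial exchange through the unsubstituted allyl terminus, which intramolecular hydrogen-bond-assisted delivery of O4, low temperature and halide-free conditions favour. C6a carries no hydrogen, so the usual palladium-induced isomerisation of vinyl oxiranes to enones by beta-hydride elimination is not available.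

Step 10
Reactants: 17 (2S,3S,5S)-5-{12-[4-(benzyloxy)phenyl]dodecyl}-2-ethenyl-3,5-dimethyloxolan-3-ol
Product: 19 (2S,3S,5S)-5-{12-[4-(benzyloxy)phenyl]dodecyl}-2-(2-hydroxyethyl)-3,5-dimethyloxolan-3-ol, via B-alkyl-9-borabicyclononane 18 (not isolated)
Conditions: 9-BBN (3 equiv), THF, 0 °C to rt; then aq. NaOH, H2O2, 0 °C to rt
Reagents that add atoms: hydrogen peroxide, OO
Why: Hydroboration–oxidation: the bulky borane adds anti-Markovnikov to the monosubstituted alkene and oxidation replaces boron by hydroxyl; any O–B bond formed at the tertiary hydroxyl is cleaved in the same work-up, and no stereocentre is involved.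

Step 11
Reactants: 19 (2S,3S,5S)-5-{12-[4-(benzyloxy)phenyl]dodecyl}-2-(2-hydroxyethyl)-3,5-dimethyloxolan-3-ol
Product: 22 (3aS,5S,6aS)-5-{12-[4-(benzyloxy)phenyl]dodecyl}-5,6a-dimethyltetrahydrofuro[3,2-b]furan-2(3H)-one, via hydroxy aldehyde 20 (not isolated), via lactol 21 (not isolated)
Conditions: TEMPO (0.2 equiv), PhI(OAc)2 (2.5 equiv), CH2Cl2, rt
Reagents that add atoms: none
Why: Oxoammonium-mediated oxidative lactonisation of a 1,4-diol: only the primary alcohol is oxidised, the cis tertiary hydroxyl on C6a captures the aldehyde as the five-membered lactol and a second oxidation gives the γ-lactone; the weakly acidic medium avoids base-induced elimination of O4 from the β-alkoxy aldehyde.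

Step 12
Reactants: 22 (3aS,5S,6aS)-5-{12-[4-(benzyloxy)phenyl]dodecyl}-5,6a-dimethyltetrahydrofuro[3,2-b]furan-2(3H)-one
Product: 23 plakortone N, (3aS,5S,6aS)-5-[12-(4-hydroxyphenyl)dodecyl]-5,6a-dimethyltetrahydrofuro[3,2-b]furan-2(3H)-one
Conditions: H2 (1 atm), 10% Pd/C, EtOAc, rt
Reagents that add atoms: none
Why: Catalytic hydrogenolysis of the benzyl aryl ether under neutral conditions; the lactone, the oxolane and the three stereocentres are inert and no alkene remains to be reduced.

## Compound list

1 | 4-(benzyloxy)benzyl chloride | ClCc1ccc(OCc2ccccc2)cc1 | starting material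
2 | 1,10-dibromodecane | BrCCCCCCCCCCBr | starting material
3 | [4-(benzyloxy)benzyl]magnesium chloride | Cl[Mg]Cc1ccc(OCc2ccccc2)cc1 | intermediate (not isolated)
4 | 1-(benzyloxy)-4-(11-bromoundecyl)benzene | BrCCCCCCCCCCCc1ccc(OCc2ccccc2)cc1 | intermediate
5 | (R)-2-methylglycidol, [(2R)-2-methyloxiran-2-yl]methanol | OC[C@]1(C)CO1 | starting material
6 | {11-[4-(benzyloxy)phenyl]undecyl}magnesium bromide | Br[Mg]CCCCCCCCCCCc1ccc(OCc2ccccc2)cc1 | intermediate (not isolated)
7 | (2S)-14-[4-(benzyloxy)phenyl]-2-methyltetradecane-1,2-diol | OC[C@](O)(C)CCCCCCCCCCCCc1ccc(OCc2ccccc2)cc1 | intermediate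
8 | (2S)-14-[4-(benzyloxy)phenyl]-2-hydroxy-2-methyltetradecyl 4-methylbenzenesulfonate (formed as its sodium alkoxide) | Cc1ccc(cc1)S(=O)(=O)OC[C@](O)(C)CCCCCCCCCCCCc1ccc(OCc2ccccc2)cc1 | intermediate (not isolated)
9 | (2S)-2-{12-[4-(benzyloxy)phenyl]dodecyl}-2-methyloxirane | C[C@]1(CCCCCCCCCCCCc2ccc(OCc3ccccc3)cc2)CO1 | intermediate
10 | (4S)-16-[4-(benzyloxy)phenyl]-4-methylhexadec-1-yn-4-ol | C#CC[C@@](C)(O)CCCCCCCCCCCCc1ccc(OCc2ccccc2)cc1 | intermediate
11 | (E)-alkenyl(dimethyl)alane of 10, as its dimethylaluminium alkoxide | C[Al](C)/C=C(\C)C[C@@](C)(O[Al](C)C)CCCCCCCCCCCCc1ccc(OCc2ccccc2)cc1 | intermediate (not isolated)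
12 | lithium (E)-alkenyl(butyl)dimethylalanate derived from 11 | [Li+].CCCC[Al-](C)(C)/C=C(\C)C[C@@](C)(O[Al](C)C)CCCCCCCCCCCCc1ccc(OCc2ccccc2)cc1 | intermediate (not isolated)
13 | (2E,5S)-17-[4-(benzyloxy)phenyl]-3,5-dimethylheptadec-2-ene-1,5-diol | OC/C=C(\C)C[C@@](C)(O)CCCCCCCCCCCCc1ccc(OCc2ccccc2)cc1 | intermediate
14 | [(2S,3S)-3-{(2S)-14-[4-(benzyloxy)phenyl]-2-hydroxy-2-methyltetradecyl}-3-methyloxiran-2-yl]methanol | C[C@](O)(CCCCCCCCCCCCc1ccc(OCc2ccccc2)cc1)C[C@]1(C)O[C@H]1CO | intermediate
15 | (2R,3S)-3-{(2S)-14-[4-(benzyloxy)phenyl]-2-hydroxy-2-methyltetradecyl}-3-methyloxirane-2-carbaldehyde | C[C@](O)(CCCCCCCCCCCCc1ccc(OCc2ccccc2)cc1)C[C@]1(C)O[C@H]1C=O | intermediate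
16 | (2S)-14-[4-(benzyloxy)phenyl]-1-[(2S,3S)-3-ethenyl-2-methyloxiran-2-yl]-2-methyltetradecan-2-ol | C[C@](O)(CCCCCCCCCCCCc1ccc(OCc2ccccc2)cc1)C[C@]1(C)O[C@H]1C=C | intermediate
17 | (2S,3S,5S)-5-{12-[4-(benzyloxy)phenyl]dodecyl}-2-ethenyl-3,5-dimethyloxolan-3-ol | C[C@]1(CCCCCCCCCCCCc2ccc(OCc3ccccc3)cc2)C[C@](C)(O)[C@H](C=C)O1 | intermediate
18 | 9-{2-[(2S,3S,5S)-5-{12-[4-(benzyloxy)phenyl]dodecyl}-3-hydroxy-3,5-dimethyloxolan-2-yl]ethyl}-9-borabicyclo[3.3.1]nonane | C[C@]1(CCCCCCCCCCCCc2ccc(OCc3ccccc3)cc2)C[C@](C)(O)[C@H](CCB2C3CCCC2CCC3)O1 | intermediate (not isolated)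
19 | (2S,3S,5S)-5-{12-[4-(benzyloxy)phenyl]dodecyl}-2-(2-hydroxyethyl)-3,5-dimethyloxolan-3-ol | C[C@]1(CCCCCCCCCCCCc2ccc(OCc3ccccc3)cc2)C[C@](C)(O)[C@H](CCO)O1 | intermediate
20 | 2-[(2S,3S,5S)-5-{12-[4-(benzyloxy)phenyl]dodecyl}-3-hydroxy-3,5-dimethyloxolan-2-yl]acetaldehyde | C[C@]1(CCCCCCCCCCCCc2ccc(OCc3ccccc3)cc2)C[C@](C)(O)[C@H](CC=O)O1 | intermediate (not isolated)
21 | (3aS,5S,6aS)-5-{12-[4-(benzyloxy)phenyl]dodecyl}-5,6a-dimethylhexahydrofuro[3,2-b]furan-2-ol (both anomers) | C[C@]1(CCCCCCCCCCCCc2ccc(OCc3ccccc3)cc2)C[C@]2(C)OC(O)C[C@@H]2O1 | intermediate (not isolated)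
22 | (3aS,5S,6aS)-5-{12-[4-(benzyloxy)phenyl]dodecyl}-5,6a-dimethyltetrahydrofuro[3,2-b]furan-2(3H)-one | C[C@]1(CCCCCCCCCCCCc2ccc(OCc3ccccc3)cc2)C[C@]2(C)OC(=O)C[C@@H]2O1 | intermediate
23 | plakortone N, (3aS,5S,6aS)-5-[12-(4-hydroxyphenyl)dodecyl]-5,6a-dimethyltetrahydrofuro[3,2-b]furan-2(3H)-one | C[C@]1(CCCCCCCCCCCCc2ccc(O)cc2)C[C@]2(C)OC(=O)C[C@@H]2O1 | target

## Step count and risk

Total step count: 12. Longest linear sequence: 12 steps (1 to 23); compounds 2 and 5 enter at steps 1 and 2.

**Step 9 (key step).** The most likely failure is loss of configuration at C3a. If attack by the hindered tertiary oxygen is slow, the allyl complex can exchange faces by pi-sigma-pi isomerisation through its unsubstituted terminus. Closure by the C6a alkoxide onto the distal carbon, or acid-type opening of the sensitive oxirane before the catalyst acts, are the other leaks. The fallback leaves the allyl route altogether and sets out from 14. Iodination (I2, PPh3, imidazole) should give the epoxy iodide F1. Zinc dust in ethanol should open it reductively to the ene-diol F2, in which the C6a–O bond is retained and C3a has become a vinyl carbon. F2 would then undergo the known hydroxycyclisation–carbonylation–lactonisation with PdCl2 (divalent palladium, catalytic), CuCl2 (divalent copper, 3 equiv), NaOAc and AcOH under CO. The C5 hydroxyl adds to the alkene, CO inserts, and the acyl-palladium is captured by the C6a hydroxyl, which is possible only in the cis-fused isomer. This comes back to the route at 22.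

**Step 5.** The methylalumination may be slowed or misdirected by the aluminium alkoxide. The alkenyl–metal bond may also be protonated instead of hydroxymethylated, because the alanate reacts sluggishly with depolymerising formaldehyde. The fallback sets out from 10 and builds the alkene by hydroxyl-directed chemistry. Double deprotonation (n-BuLi) and (CH2O)n give the propargylic diol F3. trans-Hydroalumination with NaAlH2(OCH2CH2OMe)2, directed by the propargylic alkoxide, followed by I2 gives the (Z)-iodo allylic alcohol F4 with iodine on C6a cis to the hydroxymethyl group. Me2CuLi then replaces iodine by methyl with retention. This comes back to the route at 13.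

**Step 6.** The 1,5-diol may sequester the titanium catalyst, and the C5 hydroxyl may attack the new oxirane under Lewis acid activation; face selectivity may also suffer. The fallback sets out from 13 and removes the need for a directing hydroxyl. MnO2 gives the enal F5 and Ph3P=CH2 gives the diene F6. A Shi epoxidation with the enantiomer of the fructose-derived ketone (made from L-sorbose) and KHSO5 at buffered pH should oxidise the trisubstituted alkene selectively. This comes back to the route at 16.

**Step 2.** Bromide may open the oxirane to a halohydrin, and the aggregated magnesium alkoxide may react slowly; one equivalent of 6 is also consumed as base. The fallback sets out from 5 and uses an activated electrophile. TsCl, Et3N and catalytic DMAP give the glycidyl tosylate F7. Compound 6 (1.2 equiv) with catalytic CuI opens its oxirane to the hydroxy tosylate, which is compound 8, now isolated. K2CO3 in MeOH then closes it. This comes back to the route at 8 and, after the closure, at 9.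

## Further compounds

F1 | step 9 | (2S)-14-[4-(benzyloxy)phenyl]-1-[(2S,3R)-3-(iodomethyl)-2-methyloxiran-2-yl]-2-methyltetradecan-2-ol | C[C@](O)(CCCCCCCCCCCCc1ccc(OCc2ccccc2)cc1)C[C@]1(C)O[C@H]1CI
F2 | step 9 | (3S,5S)-17-[4-(benzyloxy)phenyl]-3,5-dimethylheptadec-1-ene-3,5-diol | C[C@](O)(CCCCCCCCCCCCc1ccc(OCc2ccccc2)cc1)C[C@](C)(O)C=C
F3 | step 5 | (5S)-17-[4-(benzyloxy)phenyl]-5-methylheptadec-2-yne-1,5-diol | OCC#CC[C@@](C)(O)CCCCCCCCCCCCc1ccc(OCc2ccccc2)cc1
F4 | step 5 | (2Z,5S)-17-[4-(benzyloxy)phenyl]-3-iodo-5-methylheptadec-2-ene-1,5-diol | OC/C=C(\I)C[C@@](C)(O)CCCCCCCCCCCCc1ccc(OCc2ccccc2)cc1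
F5 | step 6 | (2E,5S)-17-[4-(benzyloxy)phenyl]-5-hydroxy-3,5-dimethylheptadec-2-enal | O=C/C=C(\C)C[C@@](C)(O)CCCCCCCCCCCCc1ccc(OCc2ccccc2)cc1
F6 | step 6 | (3E,6S)-18-[4-(benzyloxy)phenyl]-4,6-dimethyloctadeca-1,3-dien-6-ol | C=C/C=C(\C)C[C@@](C)(O)CCCCCCCCCCCCc1ccc(OCc2ccccc2)cc1
F7 | step 2 | [(2S)-2-methyloxiran-2-yl]methyl 4-methylbenzenesulfonate | Cc1ccc(cc1)S(=O)(=O)OC[C@]1(C)CO1
A1 | alternative 1 | cis-1,3-dimethylcyclopent-4-ene-1,3-diol, (1R,3S), meso | O[C@@]1(C)C[C@@](C)(O)C=C1
A2 | alternative 1 | (1S,3R)-1,3-dimethyl-3-[(triethylsilyl)oxy]cyclopent-4-en-1-yl prop-2-enoate | C=CC(=O)O[C@@]1(C)C[C@@](C)(O[Si](CC)(CC)CC)C=C1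
A3 | alternative 1 | 1-(benzyloxy)-4-(dodec-11-en-1-yl)benzene | C=CCCCCCCCCCCc1ccc(OCc2ccccc2)cc1
A4 | alternative 1 | (5S)-5-{(2R,3E)-14-[4-(benzyloxy)phenyl]-2-methyl-2-[(triethylsilyl)oxy]tetradec-3-en-1-yl}-5-methylfuran-2(5H)-one | O=C1C=C[C@](C)(C[C@@](C)(O[Si](CC)(CC)CC)/C=C/CCCCCCCCCCc2ccc(OCc3ccccc3)cc2)O1
A5 | alternative 2 | (4S)-16-[4-(benzyloxy)phenyl]-4-(ethenyloxy)-4-methylhexadecan-2-one | CC(=O)C[C@@](C)(OC=C)CCCCCCCCCCCCc1ccc(OCc2ccccc2)cc1
A6 | alternative 2 | (3aS,5S,6aS)-5-{12-[4-(benzyloxy)phenyl]dodecyl}-5,6a-dimethyltetrahydrofuro[3,2-b]furan-2(3H)-one | C[C@]1(CCCCCCCCCCCCc2ccc(OCc3ccccc3)cc2)C[C@]2(C)OC(=O)C[C@@H]2O1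
A7 | alternative 3 | (2S,3R)-2-{12-[4-(benzyloxy)phenyl]dodecyl}-2,4-dimethyl-2,3-dihydrofuran-3-yl acetate | C[C@]1(CCCCCCCCCCCCc2ccc(OCc3ccccc3)cc2)[C@H](OC(C)=O)C(C)=CO1
A8 | alternative 3 | (3aS,5S,6R,6aR)-5-{12-[4-(benzyloxy)phenyl]dodecyl}-6-iodo-5,6a-dimethyltetrahydrofuro[3,2-b]furan-2(3H)-one | C[C@]1(CCCCCCCCCCCCc2ccc(OCc3ccccc3)cc2)[C@@H](I)[C@]2(C)OC(=O)C[C@@H]2O1
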